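**Plan**

1. Locants: ring A is the trione ring (C1 spiro, C2 and C6 carbonyls, C3 acyl-bearing, C4 enol, C5 gem-diprenyl). Ring B is the spiro cyclohexane and ring C the cyclopentane, with primed octahydroindene locants (C5' = C1 is the spiro carbon, C3' and C7' are the carbinol carbons, C3a'/C7a' the ring fusion).
2. Cuts, in order: the two prenyl–C5 bonds; C2–C3 and C5–C6 of ring A (Claisen bonds), leaving a spiro malonate whose axial carboxyl is a γ-lactone to the C7' oxygen; C5'–C6' (radical closure of ring B onto an isopropenyl group) and C4'=C5' (Knoevenagel); finally C3'–C3a' of ring C (aldol), the keto aldehyde being re-closed to the cyclohexane-1,2-diol of limonene.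
3. Forward: ring C by one-carbon contraction of the p-menthane ring, then ring B together with the quaternary spiro carbon, then ring A, with the prenyl groups last.
4. Enabling feature: carbinol carbon C3' is β to C4', the CH2 between C3a' and the spiro carbon. With C4' as CHO, ring C is the intramolecular aldol adduct of a 6-oxoheptanal carrying an isopropenyl branch (later C7', its methyl and C6') on C7a'; that chain is p-menth-8-ene-1,2-diol cleaved between its two carbinol carbons.
5. Stereochemistry: C7a' is bought (C4 of (R)-limonene). C3a' and C3' are relayed from it in the aldol. C7' and the spiro carbon both follow from the lactone that only the axial ester can form in the radical step, which tells the two carbonyl groups on C5' apart before ring A is built.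

Key step: step 1

Remark: the β-triketones of the last three steps are mixtures of enol tautomers and each is written as one of them; the limonene diol, dimethyl malonate, 5-methylhexane-2,4-dione and prenyl bromide are taken as purchased.

**Route**

Step 1
Reactants: 1 (1S,2S,4R)-1-methyl-4-(prop-1-en-2-yl)cyclohexane-1,2-diol
Product: 3 (1S,2R,5R)-2-hydroxy-2-methyl-5-(prop-1-en-2-yl)cyclopentane-1-carbaldehyde, via keto aldehyde 2 (not isolated)
Conditions: PhI(OAc)2, CH2Cl2, 0 °C to rt; then L-proline (20 mol %), rt
Reagents that add atoms: none
Why: PhI(OAc)2 cleaves the glycol C1–C2 bond of 1 to the 1,6-keto aldehyde 2, L-proline then forms the enamine of the aldehyde, and its α-carbon adds to the methyl ketone through a hydrogen-bonded transition state (carboxylic acid to ketone oxygen), so the six-membered p-menthane ring is re-closed one carbon smaller and the expelled ring carbon ends as the formyl group. The closest known reaction type is the proline-catalysed enolexo intramolecular aldol addition of keto aldehydes with the aldehyde as donor and the ketone as acceptor, which gives cis-β-hydroxy aldehydes, and the amine-catalysed aldol condensation of this same keto aldehyde shows the same regiochemistry. The one ring closed, the cyclopentane, forms by 5-exo-trig attack in the 5-enolexo mode. The carbinol centre C2 is set by the cyclic hydrogen-bonded transition state, which places OH cis to CHO, and the formyl-bearing centre C1 is set by the enamine face that L-proline exposes, which is the face anti to the isopropenyl group on the bought and untouched centre C5, so catalyst and substrate should be matched; the resulting arrangement (CHO trans to both isopropenyl and methyl) is also the thermodynamic one, so epimerisation at C1 or reversible aldolisation would feed the same isomer. The step needs the aldehyde and not the ketone to act as enamine donor, which amine catalysis secures because aldehydes condense faster, and it needs to stop before dehydration to the conjugated enal, which room temperature and the absence of added base or heat should secure.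

Step 2
Reactants: 3 (1S,2R,5R)-2-hydroxy-2-methyl-5-(prop-1-en-2-yl)cyclopentane-1-carbaldehyde
Product: 4 (1S,2R,5R)-2-[(tert-butyldimethylsilyl)oxy]-2-methyl-5-(prop-1-en-2-yl)cyclopentane-1-carbaldehyde
Conditions: TBSOTf, 2,6-lutidine, CH2Cl2, −78 to 0 °C
Reagents that add atoms: tert-butyldimethylsilyl trifluoromethanesulfonate, CC(C)(C)[Si](C)(C)OS(=O)(=O)C(F)(F)F
Why: Silylation of a tertiary alcohol with a silyl triflate and a hindered base is standard silyl ether formation; it touches no stereocentre and removes the hydroxyl that would otherwise be lost by dehydration or would lactonise onto the unsaturated diester of the next step.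

Step 3
Reactants: 4 (1S,2R,5R)-2-[(tert-butyldimethylsilyl)oxy]-2-methyl-5-(prop-1-en-2-yl)cyclopentane-1-carbaldehyde; 5 dimethyl malonate
Product: 6 dimethyl 2-{[(1S,2R,5R)-2-[(tert-butyldimethylsilyl)oxy]-2-methyl-5-(prop-1-en-2-yl)cyclopentyl]methylidene}propanedioate
Conditions: TiCl4, pyridine, THF, 0 °C to rt
Reagents that add atoms: dimethyl malonate (5), COC(=O)CC(=O)OC
Why: Knoevenagel condensation with TiCl4/pyridine works at low temperature for hindered α-branched aldehydes, so the β-silyloxy aldehyde should condense without elimination; no new stereocentre is formed and C1 already holds its favoured configuration.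

Step 4
Reactants: 6 dimethyl 2-{[(1S,2R,5R)-2-[(tert-butyldimethylsilyl)oxy]-2-methyl-5-(prop-1-en-2-yl)cyclopentyl]methylidene}propanedioate
Product: 7 dimethyl 2-{[(1S,2R,5R)-2-[(tert-butyldimethylsilyl)oxy]-2-methyl-5-(prop-1-en-2-yl)cyclopentyl]methyl}propanedioate
Conditions: NaBH4, MeOH–THF, 0 °C
Reagents that add atoms: none
Why: Borohydride reduces alkylidene malonates by conjugate (1,4) hydride addition without touching the esters, the silyl ether or the isolated isopropenyl group; no new stereocentre is formed.

Step 5
Reactants: 7 dimethyl 2-{[(1S,2R,5R)-2-[(tert-butyldimethylsilyl)oxy]-2-methyl-5-(prop-1-en-2-yl)cyclopentyl]methyl}propanedioate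
Product: 8 tricyclic lactone ester (trans-fused octahydroindene with equatorial CO2Me on C5' and the axial C5' carboxyl lactonised onto the axial oxygen of C7')
Conditions: Mn(OAc)3·2H2O (2.2 equiv), AcOH, 70 °C
Reagents that add atoms: none
Why: This is an oxidative free-radical cyclisation of an unsaturated malonate with trivalent manganese: the malonyl radical adds 6-endo to the CH2 end of the 1,1-disubstituted alkene (closing ring B trans-fused, since both ring C bonds sit equatorial on the chair), the tertiary radical at C7' is oxidised to the cation, and only the ester that is axial on C5' can reach it, so lactonisation fixes the C7' oxygen axial with methyl equatorial and marks the two carboxyl groups on the new quaternary carbon as different.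

Step 6
Reactants: 8 tricyclic lactone ester; 9 5-methylhexane-2,4-dione
Product: 11 3'-[(tert-butyldimethylsilyl)oxy]-4,7'-dihydroxy-3',7'-dimethyl-3-(2-methylpropanoyl)spiro[cyclohex-3-ene-1,5'-octahydroindene]-2,6-dione, via triketo ester 10 (not isolated)
Conditions: 9 (3 equiv), LiN(iPr)2 (6 equiv), THF, 0 °C; then 8, −78 °C to rt, then 50 °C; aq. HCl work-up
Reagents that add atoms: 5-methylhexane-2,4-dione (9), CC(=O)CC(=O)C(C)C
Why: Terminal C-acylation of a 1,3-diketone dianion by the lactone (the more electrophilic acyl group through its enforced s-trans ester geometry and strain, against a methyl ester on a quaternary carbon) followed by Claisen closure of the doubly activated CH2 onto that methyl ester, the way 3,5,7-triketo esters close to acylphloroglucinols, should build ring A with the lactone carbonyl as C6 and the acyl-bearing C3 next to the equatorial carbonyl C2, which fixes the configuration of the spiro carbon; the quaternary C1 rules out the competing aldol mode.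

Step 7
Reactants: 11 3'-[(tert-butyldimethylsilyl)oxy]-4,7'-dihydroxy-3',7'-dimethyl-3-(2-methylpropanoyl)spiro[cyclohex-3-ene-1,5'-octahydroindene]-2,6-dione
Product: 12 3',4,7'-trihydroxy-3',7'-dimethyl-3-(2-methylpropanoyl)spiro[cyclohex-3-ene-1,5'-octahydroindene]-2,6-dione
Conditions: HF·pyridine, THF, 0 °C to rt
Reagents that add atoms: none
Why: Fluoride cleavage of a silyl ether with buffered HF·pyridine is tolerated by the acidic enolised triketone and by tertiary alcohols, and no stereocentre is affected.

Step 8
Reactants: 12 3',4,7'-trihydroxy-3',7'-dimethyl-3-(2-methylpropanoyl)spiro[cyclohex-3-ene-1,5'-octahydroindene]-2,6-dione; 13 prenyl bromide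
Product: 15 target, via monoprenyl triketone 14 (not isolated)
Conditions: prenyl bromide (2.5 equiv), 10% aq. KOH, 0 °C
Reagents that add atoms: prenyl bromide (13), CC(C)=CCBr
Why: Base-mediated double C-alkylation of the one remaining ring CH2 (C5, flanked by two carbonyls) with an allylic bromide is the reaction that turns acylphloroglucinols into lupulone-type gem-diprenyl triketones; C3 is blocked by the acyl group, the tertiary alcohols are not ionised by aqueous hydroxide beside the acidic triketone, and no stereocentre is formed because C5 ends with two identical groups.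

**Compound list**

1 | (1S,2S,4R)-1-methyl-4-(prop-1-en-2-yl)cyclohexane-1,2-diol ((+)-limonene-1,2-diol) | C[C@]1(O)CC[C@@H](C(C)=C)C[C@@H]1O | starting material
2 | (3R)-6-oxo-3-(prop-1-en-2-yl)heptanal | CC(=O)CC[C@@H](C(C)=C)CC=O | intermediate
3 | (1S,2R,5R)-2-hydroxy-2-methyl-5-(prop-1-en-2-yl)cyclopentane-1-carbaldehyde (CHO trans to isopropenyl, OH cis to CHO) | O=C[C@@H]1[C@](C)(O)CC[C@H]1C(C)=C | intermediate
4 | (1S,2R,5R)-2-[(tert-butyldimethylsilyl)oxy]-2-methyl-5-(prop-1-en-2-yl)cyclopentane-1-carbaldehyde | O=C[C@@H]1[C@](C)(O[Si](C)(C)C(C)(C)C)CC[C@H]1C(C)=C | intermediate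
5 | dimethyl malonate | COC(=O)CC(=O)OC | starting material
6 | dimethyl 2-{[(1S,2R,5R)-2-[(tert-butyldimethylsilyl)oxy]-2-methyl-5-(prop-1-en-2-yl)cyclopentyl]methylidene}propanedioate | COC(=O)C(C(=O)OC)=C[C@@H]1[C@](C)(O[Si](C)(C)C(C)(C)C)CC[C@H]1C(C)=C | intermediate
7 | dimethyl 2-{[(1S,2R,5R)-2-[(tert-butyldimethylsilyl)oxy]-2-methyl-5-(prop-1-en-2-yl)cyclopentyl]methyl}propanedioate | COC(=O)C(C(=O)OC)C[C@@H]1[C@](C)(O[Si](C)(C)C(C)(C)C)CC[C@H]1C(C)=C | intermediate
8 | tricyclic lactone ester: trans-fused 3'-methyl-3'-silyloxy-octahydroindene, equatorial CO2Me on C5', axial C5' carboxyl closed as γ-lactone onto the axial oxygen of C7' (7'-methyl equatorial) | COC(=O)[C@]12C[C@H]3[C@@H](CC[C@@]3(C)O[Si](C)(C)C(C)(C)C)[C@](C)(C1)OC2=O | intermediate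
9 | 5-methylhexane-2,4-dione | CC(=O)CC(=O)C(C)C | starting material
10 | triketo ester: methyl 3'-[(tert-butyldimethylsilyl)oxy]-7'-hydroxy-3',7'-dimethyl-5'-(6-methyl-3,5-dioxoheptanoyl)octahydroindene-5'-carboxylate (acyl chain axial, ester equatorial) | COC(=O)[C@]1(C(=O)CC(=O)CC(=O)C(C)C)C[C@H]2[C@@H](CC[C@@]2(C)O[Si](C)(C)C(C)(C)C)[C@@](C)(O)C1 | intermediate
11 | 3'-[(tert-butyldimethylsilyl)oxy]-4,7'-dihydroxy-3',7'-dimethyl-3-(2-methylpropanoyl)spiro[cyclohex-3-ene-1,5'-octahydroindene]-2,6-dione (7'-OH cis to the C6 carbonyl) | C1C(=O)[C@]2(C[C@H]3[C@@H](CC[C@@]3(C)O[Si](C)(C)C(C)(C)C)[C@@](C)(O)C2)C(=O)C(C(=O)C(C)C)=C1O | intermediate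
12 | 3',4,7'-trihydroxy-3',7'-dimethyl-3-(2-methylpropanoyl)spiro[cyclohex-3-ene-1,5'-octahydroindene]-2,6-dione | C1C(=O)[C@]2(C[C@H]3[C@@H](CC[C@@]3(C)O)[C@@](C)(O)C2)C(=O)C(C(=O)C(C)C)=C1O | intermediate
13 | prenyl bromide (1-bromo-3-methylbut-2-ene) | CC(C)=CCBr | starting material
14 | monoprenyl triketone: 5-(3-methylbut-2-enyl) derivative of 12, enol form | CC(C)=CCC1=C(O)[C@]2(C[C@H]3[C@@H](CC[C@@]3(C)O)[C@@](C)(O)C2)C(=O)C(C(=O)C(C)C)=C1O | intermediate
15 | target | CC(C)=CCC1(CC=C(C)C)C(=O)[C@]2(C[C@H]3[C@@H](CC[C@@]3(C)O)[C@@](C)(O)C2)C(=O)C(C(=O)C(C)C)=C1O | target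

**Count and risks**

Total step count: 8. Longest linear sequence: 8 steps (1 to 15).

Steps most likely to fail:

Step 6. The dianion may attack the methyl ester first instead of the lactone, which would lose the regiochemical relay and with it control at the spiro carbon, or the sequence may stall after acylation without Claisen closure. The fallback sets out from 8 and returns at 11. Saponification (LiOH, THF–H2O) and acidification, after which only the axial carboxyl can re-lactonise, should give the lactone acid F1. Oxalyl chloride with catalytic DMF converts it to the acid chloride F2. C-acylation of the magnesium enolate of 9 (MgCl2, pyridine, CH2Cl2) then gives the triacylmethane F3, in which the carbon carrying the isobutyryl group is joined to the former free carboxyl carbon by an intermolecular step of unambiguous regiochemistry. Excess LiN(SiMe3)2 in THF (−78 °C to rt) deprotonates the acetyl methyl, which closes onto the lactone carbonyl (Claisen) to give 11.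

Step 5. Closure may go 5-exo instead of 6-endo, the tertiary cation may lose a proton instead of being captured by the ester, or slow enolisation of the malonate may lead to decomposition at the temperature needed. The fallback sets out from 7 and returns at 8. Iodination (NaH, then N-iodosuccinimide, THF, 0 °C) gives the iodomalonate F4. Atom-transfer radical cyclisation ((Bu3Sn)2 catalytic, hν, benzene, 80 °C) should give the 6-endo tertiary iodide F5 without any oxidant. Heating F5 in toluene ionises the iodide, and the axial ester captures the cation with loss of iodomethane to give 8.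

Step 8. O-alkylation may compete with C-alkylation, and the second alkylation at the hindered carbon may stall. The fallback sets out from 12 and returns at 15. Double C-allylation through π-allyl intermediates (allyl methyl carbonate, Pd(PPh3)4, zerovalent palladium, THF) should give the gem-diallyl triketone F6. Cross-metathesis with 2-methylbut-2-ene (second-generation Grubbs catalyst, CH2Cl2, 40 °C) then converts both allyl groups into prenyl groups and gives 15.

**Further compounds**

F1 | step 6 | lactone acid: the carboxylic acid corresponding to methyl ester 8 | OC(=O)[C@]12C[C@H]3[C@@H](CC[C@@]3(C)O[Si](C)(C)C(C)(C)C)[C@](C)(C1)OC2=O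
F2 | step 6 | acid chloride of F1 | ClC(=O)[C@]12C[C@H]3[C@@H](CC[C@@]3(C)O[Si](C)(C)C(C)(C)C)[C@](C)(C1)OC2=O
F3 | step 6 | triacylmethane: lactone acylated on the central carbon of 5-methylhexane-2,4-dione | CC(=O)C(C(=O)C(C)C)C(=O)[C@]12C[C@H]3[C@@H](CC[C@@]3(C)O[Si](C)(C)C(C)(C)C)[C@](C)(C1)OC2=O
F4 | step 5 | iodomalonate: 2-iodo derivative of 7 | COC(=O)C(I)(C(=O)OC)C[C@@H]1[C@](C)(O[Si](C)(C)C(C)(C)C)CC[C@H]1C(C)=C
F5 | step 5 | tertiary iodide: dimethyl 7'-iodo-3',7'-dimethyl-3'-silyloxy-octahydroindene-5',5'-dicarboxylate (C7' configuration not fixed) | COC(=O)C1(C(=O)OC)C[C@H]2[C@@H](CC[C@@]2(C)O[Si](C)(C)C(C)(C)C)C(C)(I)C1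
F6 | step 8 | gem-diallyl triketone: 5,5-diallyl derivative of 12 | C=CCC1(CC=C)C(=O)[C@]2(C[C@H]3[C@@H](CC[C@@]3(C)O)[C@@](C)(O)C2)C(=O)C(C(=O)C(C)C)=C1O
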